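You cannot read a share at 10 s off these runs: the earliest reading stands at 6.00 min, in the grey run.

| flask | starting material | first nucleophile | second nucleophile | protic impurity | capture agent | remark | time |
|---|---|---|---|---|---|---|---|
| violet | 18 mM | 45 mM | 11 mM | 5.4 mM | 5.4 mM | run made earlier |  |
| grey | 18 mM | 45 mM | 24 mM | 5.4 mM | 5.4 mM | run made earlier |  |
| amber | 9 mM | 45 mM | 16.2 mM | 5.4 mM | 5.4 mM | run made earlier |  |
| flask | 18 mM | 45.0 mM | 16.2 mM | 5.40 mM | 5.40 mM |  | 2.0 h |

| run | time / min | other capture product / % | target / % |
|---|---|---|---|
| violet | 15.0 | 4.6 | 42.4 |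
| violet | 30.0 | 5.0 | 40.8 |
| violet | 50.0 | 4.5 | 40.8 |
| violet | 60.0 | 4.6 | 41.0 |
| violet | 80.0 | 4.5 | 41.1 |
| violet | 90.0 | 5.0 | 41.2 |
| grey | 6.00 | 9.3 | 32.4 |
| grey | 20.0 | 10.0 | 37.8 |
| grey | 30.0 | 8.7 | 38.0 |
| grey | 50.0 | 8.4 | 38.9 |
| grey | 80.0 | 9.2 | 38.2 |
| grey | 90.0 | 10.2 | 38.1 |
| amber | 8.00 | 4.4 | 20.8 |
| amber | 25.0 | 4.9 | 22.6 |
| amber | 40.0 | 3.1 | 22.3 |
| amber | 60.0 | 4.6 | 23.1 |
| amber | 90.0 | 4.7 | 23.0 |

(each reading ± 0.5 percentage points)

- share of other capture product in other capture product plus target at 10 s
- share of other capture product in other capture product plus target at 5.0 min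
- share of other capture product in other capture product plus target at 2.0 h
- which of other capture product and target there is more of at 2.0 h

What you can use is the plateau. My rule of thumb: if both nucleophiles compete for the same thing, late other capture product over target should go as the second nucleophile charge over the first nucleophile charge. In the violet run, the readings from 30.0 min on give a ratio of 0.115 at charges of 0.611 and 2.50 of the starting material, so 0.471. The grey run, from 20.0 min on, gives 0.243 at 1.33 and 2.50, so 0.456. Their mean, 0.464, is the capture weight: an apparent selectivity factor for a whole run, taken on the charges and read from scattered readings.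

This flask holds second nucleophile at 0.900 and first nucleophile at 2.50 of the starting material, a charge ratio of 0.360. So late other capture product over target is 0.167, target leads, and the late share is 14.3 %.

The border is a ratio of times. Here 5.0 min is 0.833 of the earliest time read, and 10 s is 0.0278 of it. In the grey run the ratio at that first reading is 0.287, above its late value, so as read the ratio in that run drifts downward. I therefore expect this flask's share to fall towards my late value as time runs, but these runs give no number for 10 s.

The forecast says 65 % at 10 s (25 % to 92 %), calling that share “very uncertain but high”, then 18.3 % at 5.0 min and 14.9 % at 2.0 h, a little above mine, with target ahead.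

This flask gives 38.9 %, 17.3 % and 14.6 %, with target ahead at 39.7 % against 6.81 %.

    starting material → open intermediate (k = 0.00590 s⁻¹)
    first nucleophile + open intermediate → target (k = 410 M⁻¹ s⁻¹)
    second nucleophile + open intermediate → other capture product (k = 780 M⁻¹ s⁻¹)
    open intermediate → solvolysis product (k = 10.0 s⁻¹)
    starting material + protic impurity → quenched substrate (k = 68.0 M⁻¹ s⁻¹)
    second nucleophile → decomposed reagent (k = 0.0150 s⁻¹)
    open intermediate + capture agent → trapped intermediate (k = 2.00 M⁻¹ s⁻¹)

At 2.00 h this flask holds 15.0 mM of decomposed reagent. Put through the same reckoning, this flask's end values give a capture weight of 0.476 against my 0.464, and its share at 10 s gives the larger figure of 1.77. At that time the forecast stood 26 percentage points high.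

In a neighbour flask with 11 mM of first nucleophile and all else as in this flask, the capture weight gives a ratio of 0.683 and a late share of 40.6 %. That neighbour flask computes to 39.8 %.

The data are simulated for an exercise; the scatter is artificial.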